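## Analysis of the target

Target 22 is an 18-membered macrocycle built from four benzene rings. Ring A is the dihydroxy ring: a 1,2-diol with an aryloxy group next to it and the ethylene bridge meta to both. Ring B is para-linked, ring C is the 1,2,3-trisubstituted monohydroxy ring (C1 bears CH2, C2 the ether oxygen, C3 the hydroxyl), and ring D is meta-linked. The rings are joined by two diaryl ether bonds (A–O–B and C–O–D), a CH2CH2 bridge (A to D) and a CH(OH)CH2 bridge (B to C).

There is a single stereocenter, the benzylic carbinol carbon on ring B, with S configuration, so only absolute control is needed. The sensitive groups are the ring A catechol, which oxidizes in air under base, and the benzylic alcohol para to an aryloxy donor, which ionizes under acid. Strong Lewis acids such as those used to cleave methyl ethers are therefore excluded at the end, and the final deprotections must be neutral.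

The hard problems are the macrocyclization and the C–O–D ether. The oxygen on C2 of ring C lies between the CH2 group and the neighbouring phenol oxygen, and ring D has no activating group, so this is a di-ortho-substituted phenol that would have to be arylated by an unactivated arene. The strategy rests on the fact that this same oxygen is easily acylated: an aryl ester O–C(=O)–ring D can stand in for the ether, leaving one carbon atom to be extruded from the ring.

## Retrosynthetic reasoning

**22 back to 21 and 20 (protecting groups).** The last two operations are fluoride desilylation (21 to 22) and neutral hydrogenolysis (20 to 21). In 20 the carbinol is a TBS ether, the ring C hydroxyl a benzyl ether and the ring A catechol a diphenylmethylene ketal. A silyl ether on the ring C oxygen was deliberately avoided: at the lactonization stage its neighbour is a free phenoxide, and a silyl shift between the two adjacent oxygens would leave the wrong oxygen to be acylated. A benzyl group cannot migrate.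

**20 back to 19 (key disconnection).** The bond from the ring C oxygen to the ring D carbon is cut by inserting a carbonyl group, which gives the 19-membered aryl ester 19. In the forward direction a zerovalent nickel catalyst must insert into the acyl C–O bond, lose the carbonyl carbon and join oxygen and aryl carbon on the metal. The most hindered bond of the macrocycle is thus formed between two groups already held together, and the ring contracts from 19 to 18 members.

**19 back to 17 (ester C–O bond).** The ester bond at the ring C phenol is opened to seco acid 17. The forward reaction is a Yamaguchi macrolactonization through mixed anhydride 18. It only needs an activated acyl group to reach a phenol whose sole free neighbour oxygen is blocked, so the regiochemistry is fixed.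

**17 back to 16 and 15 (unmasking).** The acid comes from methyl ester 16 by saponification, and the ring C phenol from its 4-methoxybenzyl ether 15 by oxidative cleavage. The temporary group must survive enolate chemistry two steps earlier. A silyl group could shift to the enolate oxygen and an acyl group would be attacked by the enolate, so a 4-methoxybenzyl ether was chosen, which is orthogonal to the benzyl ether, ketal and silyl ether.

**15 back to 14 and 13 (stereocenter).** The silyl ether comes from alcohol 14, and the carbinol C–H bond is cut back to ketone 13. Asymmetric transfer hydrogenation of an open-chain aryl benzyl ketone is a dependable way to set a benzylic carbinol. Doing it before ring closure keeps the stereocontrol independent of macrocycle conformation.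

**13 back to 9 and 12 (CH2–ring C bond).** The bond between the ketone α-carbon and ring C is cut, giving methyl ketone 9 and aryl bromide 12. The forward reaction is a palladium-catalysed ketone α-arylation with a weak base, which the methyl ester tolerates.

**12 back to 11 and 10 (ring C building block).** The 4-methoxybenzyl ether 12 comes from bromophenol 11, which arises by ortho-bromination of 10. Starting from the monobenzyl ether of catechol fixes which oxygen stays protected to the end and which one becomes the ester and later the ether oxygen.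

**9 back to 7 and 8 (A–O–B ether).** The ether is cut at the ring B carbon, where the para-acetyl group of 8 activates fluoride displacement by phenol 7. This is done on the methyl ketone, before α-arylation, because the more acidic deoxybenzoin would form an enolate that deactivates the ring toward substitution.

**7 back to 6, then 2 and 4 (ethylene bridge).** The CH2CH2 bridge comes from stilbene 6 by alkene hydrogenation, and 6 from a Wittig reaction of aldehyde 2 with the ylide 5 of phosphonium salt 4, which is made from 3. The Wittig step is placed before the ether formation so that an aldehyde and a methyl ketone never meet under base. Aldehyde 2 comes from 1 by bridging two adjacent hydroxyls, which leaves exactly one phenol free by symmetry.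

## Alternatives that were turned down

**Alternative 1: ring A carried as a cyclohexenone.**
- Disconnection: the A–O–B ether, with ring A at the oxidation level of a cyclohexane-1,3-dione.
- Forward key step: under K2CO3 the ring B phenoxide of the open-chain chloro enone A1 adds to the chlorine-bearing enone carbon and expels chloride, giving the 18-membered aryloxy enone A2.
- For: addition–elimination at a vinylogous acid chloride needs no aromatic activation and is a well-established reaction type. On precedent of the ring-closing step itself this alternative is stronger than the chosen route.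
- Against: A2 still has to be dehydrogenated to the arene in the presence of an enolizable deoxybenzoin. A1 and A2 carry methyl ethers on rings A and C, whose cleavage needs Lewis acids that the benzylic carbinol would not survive, so the ketone must be reduced last, on a free polyphenol macrocycle. The acidic CH2 of the deoxybenzoin in A1 can compete with the phenoxide as a carbon nucleophile. The hindered C–O–D ether must already be present in A1, made by an intermolecular coupling at the di-ortho-substituted phenol.
- Comparison: the chosen route offers a neutral end game, a stereocenter set early on an open chain, and an ester in place of the hindered ether during fragment assembly.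

**Alternative 2: B-alkyl Suzuki macrocyclization at the CH2–ring D bond.**
- Disconnection: the bond between the ethylene bridge and ring D.
- Forward key step: the ring A styrene of A3 is hydroborated with 9-BBN and the alkylborane is coupled with the ring D bromide under Pd(dppf)Cl2 and Cs2CO3, giving the silyl-protected macrocycle A4.
- For: the reaction is well documented for macrocycles, forms an unhindered sp3–sp2 bond far from any ortho substituent, creates no stereocenter, and A4 carries only silyl groups, so one fluoride step finishes the synthesis. On precedent and on the end game this alternative is stronger.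
- Against: A3 must already contain the C–O–D ether, so the hardest bond is moved to an intermolecular Ullmann-type coupling at the di-ortho-substituted ring C phenol. Ring D then needs two differentiated halogens, one of which must survive the construction of the B–C bridge.
- Comparison: the chosen route turns the hardest bond into an intramolecular event and needs only a plain benzoate on ring D. Its price is a ring-contracting step without direct precedent.

**Alternative 3: Nozaki–Hiyama–Kishi macrocyclization at ring B.**
- Disconnection: the bond between ring B and the carbinol carbon.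
- Forward key step: the ring B iodide of A5 adds to its ring C arylacetaldehyde under CrCl2 with catalytic NiCl2 and a chiral oxazoline sulfonamide ligand, giving the macrocyclic carbinol A6.
- For: ring and stereocenter are formed in one step, and A6 needs only desilylation. On step economy at the stereocenter this alternative is stronger.
- Against: the arylacetaldehyde in A5 is enolizable and prone to self-condensation during a slow, high-dilution addition. Ligand control must override the conformational bias of the forming macrocycle, so the configuration is less secure than in a transfer hydrogenation of an open-chain ketone. The reaction uses excess chromium, and A5 again requires the hindered C–O–D ether to be made beforehand.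
- Comparison: the chosen route sets the stereocenter by a reaction whose sense and level of induction do not depend on the ring.

Key step: step 14

## Route

Step 1
Reactants: 1 3,4,5-trihydroxybenzaldehyde
Product: 2 7-hydroxy-2,2-diphenyl-1,3-benzodioxole-5-carbaldehyde
Conditions: Ph2CCl2 (1.3 equiv), Ph2O, 175 °C
Reagents that add atoms: dichlorodiphenylmethane, ClC(Cl)(c1ccccc1)c1ccccc1
Why: Ketal formation from a geminal dichloride and a 1,2-diol; only two adjacent hydroxyls can close the five-membered dioxole and the two possible pairs are equivalent by symmetry, so exactly one phenol, meta to the formyl group, stays free.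

Step 2
Reactants: 3 methyl 3-(bromomethyl)benzoate
Product: 4 [3-(methoxycarbonyl)benzyl]triphenylphosphonium bromide
Conditions: PPh3, toluene, 90 °C
Reagents that add atoms: triphenylphosphine, c1ccc(cc1)P(c1ccccc1)c1ccccc1
Why: SN2 quaternization of the phosphine by a primary benzylic bromide; the salt should precipitate from toluene.

Step 3
Reactants: 2 7-hydroxy-2,2-diphenyl-1,3-benzodioxole-5-carbaldehyde; 4 [3-(methoxycarbonyl)benzyl]triphenylphosphonium bromide
Product: 6 methyl 3-[2-(7-hydroxy-2,2-diphenyl-1,3-benzodioxol-5-yl)ethenyl]benzoate (E/Z mixture), via phosphonium ylide 5 (not isolated)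
Conditions: K2CO3 (4 equiv), 18-crown-6 (10 mol %), THF, reflux
Reagents that add atoms: none
Why: Wittig olefination with a semistabilized benzylic ylide under solid–liquid phase-transfer conditions, which spare the methyl ester; the phenol is carried as its phenoxide, which is meta to the formyl group and so does not deactivate it by resonance, and the alkene geometry is irrelevant because the double bond is saturated next.

Step 4
Reactants: 6 methyl 3-[2-(7-hydroxy-2,2-diphenyl-1,3-benzodioxol-5-yl)ethenyl]benzoate (E/Z mixture)
Product: 7 methyl 3-[2-(7-hydroxy-2,2-diphenyl-1,3-benzodioxol-5-yl)ethyl]benzoate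
Conditions: H2 (1 atm), 10% Pd/C, Ph2S (cat.), EtOAc, rt
Reagents that add atoms: none
Why: Heterogeneous alkene hydrogenation; the sulfide-poisoned palladium catalyst saturates C=C bonds but should not cleave benzylic C–O bonds, so the diphenylmethylene ketal stays in place.

Step 5
Reactants: 7 methyl 3-[2-(7-hydroxy-2,2-diphenyl-1,3-benzodioxol-5-yl)ethyl]benzoate; 8 4'-fluoroacetophenone
Product: 9 methyl 3-{2-[7-(4-acetylphenoxy)-2,2-diphenyl-1,3-benzodioxol-5-yl]ethyl}benzoate
Conditions: Cs2CO3, DMSO, 90 °C
Reagents that add atoms: none
Why: Nucleophilic aromatic substitution (addition–elimination through a Meisenheimer intermediate) at the fluoride para to the acetyl group; the carbonate ionizes the phenol and not the far less acidic methyl ketone, and anhydrous conditions keep the methyl ester.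

Step 6
Reactants: 10 2-(benzyloxy)phenol
Product: 11 2-(benzyloxy)-6-bromophenol
Conditions: NBS (1.0 equiv), i-Pr2NH (10 mol %), CH2Cl2, 0 °C
Reagents that add atoms: N-bromosuccinimide, O=C1CCC(=O)N1Br
Why: Amine-mediated ortho-bromination of a phenol; the N-bromoamine formed in the flask is hydrogen-bonded to the phenol OH and delivers bromine to the one free ortho position, overriding the usual para preference.

Step 7
Reactants: 11 2-(benzyloxy)-6-bromophenol
Product: 12 1-(benzyloxy)-3-bromo-2-[(4-methoxybenzyl)oxy]benzene
Conditions: 4-methoxybenzyl chloride, K2CO3, Bu4NI (cat.), DMF, 50 °C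
Reagents that add atoms: 4-methoxybenzyl chloride, COc1ccc(CCl)cc1
Why: Williamson ether synthesis; the 4-methoxybenzyl ether is inert to enolates and to palladium and can later be removed oxidatively beside a plain benzyl ether.

Step 8
Reactants: 9 methyl 3-{2-[7-(4-acetylphenoxy)-2,2-diphenyl-1,3-benzodioxol-5-yl]ethyl}benzoate; 12 1-(benzyloxy)-3-bromo-2-[(4-methoxybenzyl)oxy]benzene
Product: 13 methyl 3-{2-[7-(4-{[3-(benzyloxy)-2-[(4-methoxybenzyl)oxy]phenyl]acetyl}phenoxy)-2,2-diphenyl-1,3-benzodioxol-5-yl]ethyl}benzoate
Conditions: Pd2(dba)3 (2.5 mol %), Xantphos (6 mol %), K3PO4 (2.5 equiv), toluene, 90 °C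
Reagents that add atoms: none
Why: Palladium-catalysed ketone α-arylation (oxidative addition of the aryl bromide to zerovalent palladium, enolate formation by K3PO4, C–C reductive elimination); the weak base spares the methyl ester, and a second arylation is disfavoured because the product enolate is stabilized and hindered by the ortho-substituted aryl group.

Step 9
Reactants: 13 methyl 3-{2-[7-(4-{[3-(benzyloxy)-2-[(4-methoxybenzyl)oxy]phenyl]acetyl}phenoxy)-2,2-diphenyl-1,3-benzodioxol-5-yl]ethyl}benzoate
Product: 14 methyl 3-{2-[7-(4-{(1S)-2-[3-(benzyloxy)-2-[(4-methoxybenzyl)oxy]phenyl]-1-hydroxyethyl}phenoxy)-2,2-diphenyl-1,3-benzodioxol-5-yl]ethyl}benzoate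
Conditions: RuCl[(S,S)-TsDPEN](p-cymene) (2 mol %), HCO2H/Et3N (5:2), EtOAc, 40 °C
Reagents that add atoms: none
Why: Noyori asymmetric transfer hydrogenation; the ring B aryl group lies against the η6-arene of the catalyst, so the (S,S)-ligand should deliver hydride to the Re face as it does for acetophenone, and because the CH2Ar group ranks like the methyl group of acetophenone this gives the S carbinol.

Step 10
Reactants: 14 methyl 3-{2-[7-(4-{(1S)-2-[3-(benzyloxy)-2-[(4-methoxybenzyl)oxy]phenyl]-1-hydroxyethyl}phenoxy)-2,2-diphenyl-1,3-benzodioxol-5-yl]ethyl}benzoate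
Product: 15 methyl 3-{2-[7-(4-{(1S)-2-[3-(benzyloxy)-2-[(4-methoxybenzyl)oxy]phenyl]-1-[(tert-butyldimethylsilyl)oxy]ethyl}phenoxy)-2,2-diphenyl-1,3-benzodioxol-5-yl]ethyl}benzoate
Conditions: TBSCl, imidazole, DMAP (cat.), DMF, 40 °C
Reagents that add atoms: tert-butyldimethylsilyl chloride, CC(C)(C)[Si](C)(C)Cl
Why: Silylation of a secondary alcohol; the O–Si bond forms without touching the C–O bond, so the configuration is kept, and the silyl ether blocks the only hydroxyl that could compete with the phenol in the lactonization.

Step 11
Reactants: 15 methyl 3-{2-[7-(4-{(1S)-2-[3-(benzyloxy)-2-[(4-methoxybenzyl)oxy]phenyl]-1-[(tert-butyldimethylsilyl)oxy]ethyl}phenoxy)-2,2-diphenyl-1,3-benzodioxol-5-yl]ethyl}benzoate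
Product: 16 methyl 3-{2-[7-(4-{(1S)-2-[3-(benzyloxy)-2-hydroxyphenyl]-1-[(tert-butyldimethylsilyl)oxy]ethyl}phenoxy)-2,2-diphenyl-1,3-benzodioxol-5-yl]ethyl}benzoate
Conditions: DDQ (1.3 equiv), CH2Cl2/pH 7 phosphate buffer (10:1), 0 °C
Reagents that add atoms: none
Why: Oxidative cleavage of a 4-methoxybenzyl ether (hydride abstraction from the electron-rich benzylic CH2, then hydrolysis of the oxocarbenium ion); the unsubstituted benzyl ether, the ketal and the hindered benzylic silyl ether react far more slowly.

Step 12
Reactants: 16 methyl 3-{2-[7-(4-{(1S)-2-[3-(benzyloxy)-2-hydroxyphenyl]-1-[(tert-butyldimethylsilyl)oxy]ethyl}phenoxy)-2,2-diphenyl-1,3-benzodioxol-5-yl]ethyl}benzoate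
Product: 17 3-{2-[7-(4-{(1S)-2-[3-(benzyloxy)-2-hydroxyphenyl]-1-[(tert-butyldimethylsilyl)oxy]ethyl}phenoxy)-2,2-diphenyl-1,3-benzodioxol-5-yl]ethyl}benzoic acid
Conditions: LiOH·H2O, THF/MeOH/H2O (3:1:1), rt; then aq. HCl to pH 4, 0 °C
Reagents that add atoms: lithium hydroxide, [Li+].[OH-] (one carboxyl oxygen)
Why: Saponification of the methyl ester by acyl substitution; the secondary alkyl silyl ether, the benzyl ether and the ketal are stable to aqueous LiOH at room temperature.

Step 13
Reactants: 17 3-{2-[7-(4-{(1S)-2-[3-(benzyloxy)-2-hydroxyphenyl]-1-[(tert-butyldimethylsilyl)oxy]ethyl}phenoxy)-2,2-diphenyl-1,3-benzodioxol-5-yl]ethyl}benzoic acid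
Product: 19 (S)-19-membered macrolactone (ring A as diphenylmethylene ketal; ring C O-benzyl; carbinol O-TBS; aryl ester from the ring C oxygen flanked by CH2 and OBn to the ring D carbonyl), via mixed anhydride 18 (not isolated)
Conditions: 2,4,6-Cl3C6H2COCl, Et3N, THF, rt; then slow addition to DMAP, toluene (1 mM), 80 °C
Reagents that add atoms: 2,4,6-trichlorobenzoyl chloride, O=C(Cl)c1c(Cl)cc(Cl)cc1Cl (its acyl group stands in 18 and is lost again on the way to 19)
Why: Yamaguchi macrolactonization; DMAP attacks the less hindered ring D carbonyl of the mixed anhydride and the acylpyridinium ion is captured by the only free hydroxyl, the ring C phenol, under high dilution; the neighbouring oxygen is a benzyl ether, so no group can migrate and the site of acylation is fixed.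

Step 14
Reactants: 19 (S)-19-membered macrolactone
Product: 20 (S)-18-membered macrocyclic diaryl ether (ring A as diphenylmethylene ketal; ring C O-benzyl; carbinol O-TBS; ring C oxygen bonded directly to ring D)
Conditions: Ni(cod)2 (20 mol %), dcypt [3,4-bis(dicyclohexylphosphino)thiophene] (40 mol %), K3PO4 (1.5 equiv), toluene (5 mM), 150 °C, sealed tube
Reagents that add atoms: none
Why: Proposed new method: zerovalent nickel carrying the electron-rich chelating diphosphine dcypt should add oxidatively into the acyl C–O bond of the aryl ester, the ring D aryl group then shifts from the acyl carbon to nickel, CO dissociates, and the remaining aryl nickel aryloxide (divalent nickel) forms the bond from the ring C oxygen to the ring D carbon by reductive elimination; the closest known reaction type is the nickel- or palladium-catalysed decarbonylative conversion of aryl azinecarboxylates into diaryl ethers, which has not been shown for a benzoate without a coordinating ring nitrogen or for a lactone. Oxidative addition and CO loss are the steps that operate in decarbonylative couplings of simple phenyl benzoates with external partners, so the untested elementary step is C–O reductive elimination without a chelating nitrogen, which the bulky donor ligand, the high temperature and the steric compression at the di-ortho-substituted aryloxide should favour. The 18-membered ring is not closed end to end but arises by ring contraction: the 19-membered lactone becomes a 20-membered acyl nickelacycle, then a 19-membered aryl nickelacycle after CO loss, and finally the 18-membered ether on reductive elimination. No stereocenter is formed, and the (S)-carbinol carbon is a silyl ether remote from the metal with no acidifying neighbour, so it should pass unchanged. The step needs chemoselectivity for the ester C–O bond over the diaryl ether, benzyl ether, ketal and silyl ether C–O bonds; the acyl C–O bond is by far the most reactive toward zerovalent nickel, and the others have no way to turn over without a reductant or an organometallic partner. Because both partners sit on the same nickel atom, the two ortho substituents of ring C do not have to admit an external aryl electrophile, and high dilution suppresses aryloxide exchange between nickel centres, which would lead to oligomers.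

Step 15
Reactants: 20 (S)-18-membered macrocyclic diaryl ether
Product: 21 (S)-macrocyclic triphenol with the carbinol as TBS ether
Conditions: H2 (1 atm), Pd(OH)2/C, EtOAc/THF, rt
Reagents that add atoms: none
Why: Hydrogenolysis of benzylic C–O bonds removes the benzyl ether as toluene and the diphenylmethylene ketal as diphenylmethane; the diaryl ethers are inert, and the benzylic carbinol C–O bond is shielded by the bulky silyl group in a non-acidic solvent.

Step 16
Reactants: 21 (S)-macrocyclic triphenol with the carbinol as TBS ether
Product: 22 CNP0356934.1, the (S)-configured macrocyclic carbinol with three free phenols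
Conditions: Bu4NF, AcOH (1:1), THF, 0 °C to rt, under argon
Reagents that add atoms: none
Why: Fluoride-induced desilylation driven by the Si–F bond; the acetic acid buffer keeps the catechol protonated against air oxidation and avoids both acid ionization and base-induced elimination at the benzylic carbinol, whose C–O bond is not touched.

## Compound list

1 | 3,4,5-trihydroxybenzaldehyde | O=Cc1cc(O)c(O)c(O)c1 | starting material
2 | 7-hydroxy-2,2-diphenyl-1,3-benzodioxole-5-carbaldehyde | O=Cc1cc(O)c2OC(c3ccccc3)(c3ccccc3)Oc2c1 | intermediate
3 | methyl 3-(bromomethyl)benzoate | COC(=O)c1cccc(CBr)c1 | starting material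
4 | [3-(methoxycarbonyl)benzyl]triphenylphosphonium bromide | COC(=O)c1cccc(C[P+](c2ccccc2)(c2ccccc2)c2ccccc2)c1.[Br-] | intermediate
5 | methyl 3-[(triphenylphosphoranylidene)methyl]benzoate (ylide, not isolated) | COC(=O)c1cccc(C=P(c2ccccc2)(c2ccccc2)c2ccccc2)c1 | intermediate
6 | methyl 3-[2-(7-hydroxy-2,2-diphenyl-1,3-benzodioxol-5-yl)ethenyl]benzoate (E/Z mixture) | COC(=O)c1cccc(C=Cc2cc(O)c3OC(c4ccccc4)(c4ccccc4)Oc3c2)c1 | intermediate
7 | methyl 3-[2-(7-hydroxy-2,2-diphenyl-1,3-benzodioxol-5-yl)ethyl]benzoate | COC(=O)c1cccc(CCc2cc(O)c3OC(c4ccccc4)(c4ccccc4)Oc3c2)c1 | intermediate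
8 | 4'-fluoroacetophenone | CC(=O)c1ccc(F)cc1 | starting material
9 | methyl 3-{2-[7-(4-acetylphenoxy)-2,2-diphenyl-1,3-benzodioxol-5-yl]ethyl}benzoate | COC(=O)c1cccc(CCc2cc(Oc3ccc(cc3)C(C)=O)c3OC(c4ccccc4)(c4ccccc4)Oc3c2)c1 | intermediate
10 | 2-(benzyloxy)phenol | Oc1ccccc1OCc1ccccc1 | starting material
11 | 2-(benzyloxy)-6-bromophenol | Oc1c(Br)cccc1OCc1ccccc1 | intermediate
12 | 1-(benzyloxy)-3-bromo-2-[(4-methoxybenzyl)oxy]benzene | COc1ccc(COc2c(Br)cccc2OCc2ccccc2)cc1 | intermediate
13 | methyl 3-{2-[7-(4-{[3-(benzyloxy)-2-[(4-methoxybenzyl)oxy]phenyl]acetyl}phenoxy)-2,2-diphenyl-1,3-benzodioxol-5-yl]ethyl}benzoate | COC(=O)c1cccc(CCc2cc(Oc3ccc(cc3)C(=O)Cc3cccc(OCc4ccccc4)c3OCc3ccc(OC)cc3)c3OC(c4ccccc4)(c4ccccc4)Oc3c2)c1 | intermediate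
14 | methyl 3-{2-[7-(4-{(1S)-2-[3-(benzyloxy)-2-[(4-methoxybenzyl)oxy]phenyl]-1-hydroxyethyl}phenoxy)-2,2-diphenyl-1,3-benzodioxol-5-yl]ethyl}benzoate | COC(=O)c1cccc(CCc2cc(Oc3ccc(cc3)[C@@H](O)Cc3cccc(OCc4ccccc4)c3OCc3ccc(OC)cc3)c3OC(c4ccccc4)(c4ccccc4)Oc3c2)c1 | intermediate
15 | methyl 3-{2-[7-(4-{(1S)-2-[3-(benzyloxy)-2-[(4-methoxybenzyl)oxy]phenyl]-1-[(tert-butyldimethylsilyl)oxy]ethyl}phenoxy)-2,2-diphenyl-1,3-benzodioxol-5-yl]ethyl}benzoate | COC(=O)c1cccc(CCc2cc(Oc3ccc(cc3)[C@@H](O[Si](C)(C)C(C)(C)C)Cc3cccc(OCc4ccccc4)c3OCc3ccc(OC)cc3)c3OC(c4ccccc4)(c4ccccc4)Oc3c2)c1 | intermediate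
16 | methyl 3-{2-[7-(4-{(1S)-2-[3-(benzyloxy)-2-hydroxyphenyl]-1-[(tert-butyldimethylsilyl)oxy]ethyl}phenoxy)-2,2-diphenyl-1,3-benzodioxol-5-yl]ethyl}benzoate | COC(=O)c1cccc(CCc2cc(Oc3ccc(cc3)[C@@H](O[Si](C)(C)C(C)(C)C)Cc3cccc(OCc4ccccc4)c3O)c3OC(c4ccccc4)(c4ccccc4)Oc3c2)c1 | intermediate
17 | 3-{2-[7-(4-{(1S)-2-[3-(benzyloxy)-2-hydroxyphenyl]-1-[(tert-butyldimethylsilyl)oxy]ethyl}phenoxy)-2,2-diphenyl-1,3-benzodioxol-5-yl]ethyl}benzoic acid (seco acid) | OC(=O)c1cccc(CCc2cc(Oc3ccc(cc3)[C@@H](O[Si](C)(C)C(C)(C)C)Cc3cccc(OCc4ccccc4)c3O)c3OC(c4ccccc4)(c4ccccc4)Oc3c2)c1 | intermediate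
18 | mixed anhydride of 17 with 2,4,6-trichlorobenzoic acid (not isolated) | Clc1cc(Cl)c(C(=O)OC(=O)c2cccc(CCc3cc(Oc4ccc(cc4)[C@@H](O[Si](C)(C)C(C)(C)C)Cc4cccc(OCc5ccccc5)c4O)c4OC(c5ccccc5)(c5ccccc5)Oc4c3)c2)c(Cl)c1 | intermediate
19 | (S)-19-membered macrolactone: ring A diphenylmethylene ketal, ring C O-benzyl, carbinol O-TBS, aryl ester from the ring C oxygen to the ring D carbonyl | O1c2cc3cc(c2OC1(c1ccccc1)c1ccccc1)Oc1ccc(cc1)[C@@H](O[Si](C)(C)C(C)(C)C)Cc1cccc(OCc2ccccc2)c1OC(=O)c1cccc(c1)CC3 | intermediate
20 | (S)-18-membered macrocyclic diaryl ether: ring A diphenylmethylene ketal, ring C O-benzyl, carbinol O-TBS | O1c2cc3cc(c2OC1(c1ccccc1)c1ccccc1)Oc1ccc(cc1)[C@@H](O[Si](C)(C)C(C)(C)C)Cc1cccc(OCc2ccccc2)c1Oc1cccc(c1)CC3 | intermediate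
21 | (S)-macrocyclic triphenol, carbinol TBS ether | Oc1cc2cc(c1O)Oc1ccc(cc1)[C@@H](O[Si](C)(C)C(C)(C)C)Cc1cccc(O)c1Oc1cccc(c1)CC2 | intermediate
22 | CNP0356934.1, (S)-macrocyclic carbinol with three free phenols | Oc1cc2cc(c1O)Oc1ccc(cc1)[C@@H](O)Cc1cccc(O)c1Oc1cccc(c1)CC2 | target

## Step count and least certain steps

Total step count: 16. Longest linear sequence: 13 (steps 1, 3, 4, 5 and 8 to 16); steps 2, 6 and 7 make the two side fragments.

**Step 14 (key step, proposed new method).**
- What may go wrong: the catalytic cycle may stall after oxidative addition, because CO loss and C–O reductive elimination are not assisted by a ring nitrogen. The aryl nickel intermediate may be protonated, so that the carbonyl carbon is lost without ether formation. Aryloxide exchange between nickel centres may lead to oligomerization. Insertion of nickel into the benzylic C–O bonds of the benzyl ether or the ketal may drain the catalyst.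
- Fallback (known chemistry): the same bond is closed by a palladium-catalysed arylation of the phenol with an aryl chloride. It sets out from 2 and comes back at 20. Wittig reaction of 2 with commercial (3-chlorobenzyl)triphenylphosphonium chloride under the conditions of step 3 should give the stilbene 6-[2-(3-chlorophenyl)ethenyl]-2,2-diphenyl-1,3-benzodioxol-4-ol F1. Hydrogenation as in step 4, where the sulfide-poisoned catalyst leaves the aryl chloride, should give the bibenzyl phenol 6-[2-(3-chlorophenyl)ethyl]-2,2-diphenyl-1,3-benzodioxol-4-ol F2. Substitution on 8 as in step 5 should give the methyl ketone 1-[4-({6-[2-(3-chlorophenyl)ethyl]-2,2-diphenyl-1,3-benzodioxol-4-yl}oxy)phenyl]ethanone F3. Arylation with 12 as in step 8, where the Xantphos-ligated catalyst inserts into the aryl bromide and not the chloride, should give the chloro deoxybenzoin F4. Transfer hydrogenation as in step 9 should give the (S)-chloro alcohol F5, silylation as in step 10 the chloro TBS ether F6, and DDQ as in step 11 the chloro phenol F7. F7 is then cyclized at high dilution with Pd(OAc)2, t-BuXPhos and K3PO4 in toluene at 100 °C (Buchwald–Hartwig diaryl ether formation), which gives 20 directly.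

**Step 13 (macrolactonization).**
- What may go wrong: acylation of the di-ortho-substituted phenol may be slow relative to intermolecular acyl transfer, so that dimerization and oligomerization compete. The phenol may also be acylated by the activating reagent.
- Fallback: the acid is activated and isolated while the phenol is still masked, and ring closure is triggered by unmasking. It sets out from 15 and comes back at 19. Saponification of 15 as in step 12 should give the 4-methoxybenzyl-protected acid F8. EDC·HCl and pentafluorophenol should convert it into the pentafluorophenyl ester F9. DDQ as in step 11 should free the phenol to give the phenol pentafluorophenyl ester F10. Slow addition of F10 to Cs2CO3 in MeCN at high dilution should close the lactone 19 by attack of the phenoxide on the active ester.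

**Step 8 (ketone α-arylation).**
- What may go wrong: oxidative addition and reductive elimination at the aryl bromide flanked by an ortho alkoxy group may be slow with a weak base, so that double arylation or condensation of the enolate with the methyl ester competes.
- Fallback: the polarity is reversed. It sets out from 9 and 12 and comes back at 13. Phenyltrimethylammonium tribromide in THF at 0 °C should brominate the methyl ketone of 9 selectively at the side chain to give the phenacyl bromide methyl 3-{2-[7-(4-(bromoacetyl)phenoxy)-2,2-diphenyl-1,3-benzodioxol-5-yl]ethyl}benzoate F11. Bromine–lithium exchange on 12 (n-BuLi, THF, −78 °C) and transmetalation with ZnCl2 should give the arylzinc chloride [3-(benzyloxy)-2-[(4-methoxybenzyl)oxy]phenyl]zinc chloride F12, which is used in solution. Negishi coupling of F11 with F12 under NiCl2(dme) and a bipyridine ligand at −30 to 0 °C, a known arylation of α-bromo ketones that tolerates the methyl ester, should give 13.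

**Step 4 (alkene hydrogenation beside the ketal).**
- What may go wrong: partial hydrogenolysis of the diphenylmethylene ketal during saturation of the stilbene, or incomplete reduction if the catalyst is poisoned too heavily.
- Fallback: the ethylene bridge is made without an alkene to reduce. It sets out from 2 and comes back at 7, and replaces steps 2 to 4. Methylenation of 2 with Ph3P=CH2 (2.2 equiv) should give the styrene 6-ethenyl-2,2-diphenyl-1,3-benzodioxol-4-ol F13. Treatment with 9-BBN (2.2 equiv, THF) should give the B-alkyl-9-BBN adduct F14, in which the phenol is carried as its borinate. F14 is not isolated; B-alkyl Suzuki coupling with methyl 3-bromobenzoate under Pd(dppf)Cl2 and aqueous K3PO4 in THF/DMF at 60 °C, followed by hydrolysis of the borinate on work-up, should give 7.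

## Further compounds

F1 | step 14 | 6-[2-(3-chlorophenyl)ethenyl]-2,2-diphenyl-1,3-benzodioxol-4-ol (E/Z mixture) | Oc1cc(C=Cc2cccc(Cl)c2)cc2OC(c3ccccc3)(c3ccccc3)Oc12
F2 | step 14 | 6-[2-(3-chlorophenyl)ethyl]-2,2-diphenyl-1,3-benzodioxol-4-ol | Oc1cc(CCc2cccc(Cl)c2)cc2OC(c3ccccc3)(c3ccccc3)Oc12
F3 | step 14 | 1-[4-({6-[2-(3-chlorophenyl)ethyl]-2,2-diphenyl-1,3-benzodioxol-4-yl}oxy)phenyl]ethanone | CC(=O)c1ccc(cc1)Oc1cc(CCc2cccc(Cl)c2)cc2OC(c3ccccc3)(c3ccccc3)Oc12
F4 | step 14 | 2-[3-(benzyloxy)-2-[(4-methoxybenzyl)oxy]phenyl]-1-[4-({6-[2-(3-chlorophenyl)ethyl]-2,2-diphenyl-1,3-benzodioxol-4-yl}oxy)phenyl]ethanone (chloro deoxybenzoin) | Clc1cccc(CCc2cc(Oc3ccc(cc3)C(=O)Cc3cccc(OCc4ccccc4)c3OCc3ccc(OC)cc3)c3OC(c4ccccc4)(c4ccccc4)Oc3c2)c1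
F5 | step 14 | (1S)-2-[3-(benzyloxy)-2-[(4-methoxybenzyl)oxy]phenyl]-1-[4-({6-[2-(3-chlorophenyl)ethyl]-2,2-diphenyl-1,3-benzodioxol-4-yl}oxy)phenyl]ethanol (chloro alcohol) | Clc1cccc(CCc2cc(Oc3ccc(cc3)[C@@H](O)Cc3cccc(OCc4ccccc4)c3OCc3ccc(OC)cc3)c3OC(c4ccccc4)(c4ccccc4)Oc3c2)c1
F6 | step 14 | tert-butyldimethylsilyl ether of F5 (chloro TBS ether) | Clc1cccc(CCc2cc(Oc3ccc(cc3)[C@@H](O[Si](C)(C)C(C)(C)C)Cc3cccc(OCc4ccccc4)c3OCc3ccc(OC)cc3)c3OC(c4ccccc4)(c4ccccc4)Oc3c2)c1
F7 | step 14 | 2-(benzyloxy)-6-{(2S)-2-[(tert-butyldimethylsilyl)oxy]-2-[4-({6-[2-(3-chlorophenyl)ethyl]-2,2-diphenyl-1,3-benzodioxol-4-yl}oxy)phenyl]ethyl}phenol (chloro phenol) | Clc1cccc(CCc2cc(Oc3ccc(cc3)[C@@H](O[Si](C)(C)C(C)(C)C)Cc3cccc(OCc4ccccc4)c3O)c3OC(c4ccccc4)(c4ccccc4)Oc3c2)c1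
F8 | step 13 | 3-{2-[7-(4-{(1S)-2-[3-(benzyloxy)-2-[(4-methoxybenzyl)oxy]phenyl]-1-[(tert-butyldimethylsilyl)oxy]ethyl}phenoxy)-2,2-diphenyl-1,3-benzodioxol-5-yl]ethyl}benzoic acid | OC(=O)c1cccc(CCc2cc(Oc3ccc(cc3)[C@@H](O[Si](C)(C)C(C)(C)C)Cc3cccc(OCc4ccccc4)c3OCc3ccc(OC)cc3)c3OC(c4ccccc4)(c4ccccc4)Oc3c2)c1
F9 | step 13 | pentafluorophenyl ester of F8 | Fc1c(F)c(F)c(OC(=O)c2cccc(CCc3cc(Oc4ccc(cc4)[C@@H](O[Si](C)(C)C(C)(C)C)Cc4cccc(OCc5ccccc5)c4OCc4ccc(OC)cc4)c4OC(c5ccccc5)(c5ccccc5)Oc4c3)c2)c(F)c1F
F10 | step 13 | pentafluorophenyl ester of 17 (free ring C phenol) | Fc1c(F)c(F)c(OC(=O)c2cccc(CCc3cc(Oc4ccc(cc4)[C@@H](O[Si](C)(C)C(C)(C)C)Cc4cccc(OCc5ccccc5)c4O)c4OC(c5ccccc5)(c5ccccc5)Oc4c3)c2)c(F)c1F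
F11 | step 8 | methyl 3-{2-[7-(4-(bromoacetyl)phenoxy)-2,2-diphenyl-1,3-benzodioxol-5-yl]ethyl}benzoate | COC(=O)c1cccc(CCc2cc(Oc3ccc(cc3)C(=O)CBr)c3OC(c4ccccc4)(c4ccccc4)Oc3c2)c1
F12 | step 8 | [3-(benzyloxy)-2-[(4-methoxybenzyl)oxy]phenyl]zinc chloride | COc1ccc(COc2c([Zn]Cl)cccc2OCc2ccccc2)cc1
F13 | step 4 | 6-ethenyl-2,2-diphenyl-1,3-benzodioxol-4-ol | Oc1cc(C=C)cc2OC(c3ccccc3)(c3ccccc3)Oc12
F14 | step 4 | B-alkyl-9-BBN adduct of F13 with the phenol as its 9-BBN borinate | C1CC2CCCC(C1)B2Oc1cc(CCB2C3CCCC2CCC3)cc2OC(c3ccccc3)(c3ccccc3)Oc12
A1 | alternative 1 | open-chain 3-chloro-2-methoxycyclohex-2-enone with free ring B phenol (racemic) | O=C1CC(CCc2cccc(c2)Oc2c(OC)cccc2CC(=O)c2ccc(O)cc2)CC(Cl)=C1OC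
A2 | alternative 1 | macrocyclic 3-aryloxy-2-methoxycyclohex-2-enone (racemic at the ring A sp3 carbon) | O=C1CC2CC(=C1OC)Oc1ccc(cc1)C(=O)Cc1cccc(OC)c1Oc1cccc(c1)CC2
A3 | alternative 2 | (S)-open-chain ring A styrene with ring D bromide, silyl protected | C=Cc1cc(O[Si](C(C)C)(C(C)C)C(C)C)c(O[Si](C(C)C)(C(C)C)C(C)C)c(c1)Oc1ccc(cc1)[C@@H](O[Si](C)(C)C(C)(C)C)Cc1cccc(O[Si](C(C)C)(C(C)C)C(C)C)c1Oc1cccc(Br)c1
A4 | alternative 2 | (S)-macrocycle, tris-TIPS ether and carbinol TBS ether | CC(C)[Si](C(C)C)(C(C)C)Oc1cc2cc(c1O[Si](C(C)C)(C(C)C)C(C)C)Oc1ccc(cc1)[C@@H](O[Si](C)(C)C(C)(C)C)Cc1cccc(O[Si](C(C)C)(C(C)C)C(C)C)c1Oc1cccc(c1)CC2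
A5 | alternative 3 | open-chain ring B iodide with ring C arylacetaldehyde, tris-TBS ether | CC(C)(C)[Si](C)(C)Oc1cc(CCc2cccc(c2)Oc2c(CC=O)cccc2O[Si](C)(C)C(C)(C)C)cc(Oc2ccc(I)cc2)c1O[Si](C)(C)C(C)(C)C
A6 | alternative 3 | (S)-macrocyclic carbinol, tris-TBS ether | CC(C)(C)[Si](C)(C)Oc1cc2cc(c1O[Si](C)(C)C(C)(C)C)Oc1ccc(cc1)[C@@H](O)Cc1cccc(O[Si](C)(C)C(C)(C)C)c1Oc1cccc(c1)CC2
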